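In cedar, at the charged amounts and with the way back not counted, the forward conversion of J + G gives J a half-life of 1.2 s, much shorter than the run of 20 s, so I kept books on amounts before times.

    G + Q ⇌ G.Q, settled at all times (K1 = 6.0 × 10⁶ M⁻¹)
    J + G ⇌ Q + L (K2 = 12, k2 = 2200 M⁻¹ s⁻¹)
    X ⇌ J, rate k3*(cs3 - [J]) while solid is left; crystals form when [J] > cs3 (cs3 = 0.20 mM, k3 = 0.33 s⁻¹)
    J + L ⇌ J.L, settled at all times (K4 = 7700 M⁻¹)

- cedar: X 2.0 × 10⁻⁴ M; G 0.260 mM; time 20 s
- larch: X 2.0 × 10⁻⁴ M; G 0.340 mM; time 20 s

- percentages count the X that a species holds: one J.L counts as two
- L is meant together with its J.L
- solid, in amounts per volume of the solution: X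
- at the start none of X is in solution
- what has only dissolved of X counts as not reacted
- in an amount of L, one J.L counts as one L
- apart from what has only dissolved, what has gone from X into another species counts as reacted, even if it can come back
- run time (cedar): 20 s

* part of the X that has reacted (what has only dissolved counts as not reacted) at the end, cedar
* part of the X that has reacted (what has only dissolved counts as not reacted) at the end, larch
* what raising the concentration of G from its lowest to its highest value here does to the part of the X that has reacted (what has only dissolved counts as not reacted) (changes below 5 percentage points count as none) (it falls / it rises / no change)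

I took G as the limiting reagent and followed each mole of it. One G enters the conversion and yields one L and one Q. In cedar, the pairing constant times the charged [G] is 1600, so I booked a second G to G.Q for each Q. In my ledger each L therefore cost two G.

That gave my rule, the G allowance: the charged [G] divided by twice the charged [X], which is the share of X that becomes L when every Q is paired and the whole charge of G is used 65.0%. Larch gets 85.0%. Both lie below the full charge of X, so I expected J to remain.

The solid needed at least 3.03 s, less than the run, so I booked it as dissolved. The ledger counted the whole charge of G as used.

For cedar, that left 0.0700 mM of J beside 0.130 mM of L. The balance with 7700 M⁻¹ put 0.0304 mM of J into J.L, and that J counts as reacted. Cedar closed at 80.2%. The same entries for larch gave 0.0163 mM of J.L and 93.1%, so I expected the reacted part to rise with G.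

The forecast, holding that “about two G are used per L”, gave 80% for cedar and 90.6% for larch, lower than my larch figure, and said it rises.

The simulation gave 80.0% for cedar and 90.6% for larch; on raising G the reacted part did this: it rises, by 11 percentage points.

Cedar's L stood at 64.7% against its allowance of 65.0%, with 2.00% of its G free, while larch's L stood at 80.5% against 85.0%, with 5.73% free, its forward half-life for G having grown from 6.3 s at 1.81 s to 17 s at 20.0 s, and its reacted part reaching 93.2% only at 200 s. The neighbour of larch charged with 1.4 × 10⁻⁴ M of G has an allowance of 35.0%, and it ended with L at 36.7%, J holding most of the X, and a reacted part of 52.3%.

(The rate constants were set for the occasion; the rest is arithmetic.)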